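The benzene ring is built onto the end of the finished side chain. Its 1,3-dioxygenated, 5-alkylated pattern (ring C1–OH, C3–O, C5–alkyl) maps onto two partners. A 3-alkylcyclobutenone supplies C1 (its carbonyl) and C4–C6, and an ynol ether supplies C2 and C3–O. Heating the two triggers a Danheiser benzannulation that forms C1–C2 and C3–C4, closes C1–C6 and aromatises in one operation. The precursor is a cyclobut-2-enone carrying at C3 an unbranched C17 chain whose penultimate carbon is an (S)-carbinol masked as a benzoate. The stereocentre comes from (S)-propylene oxide, and the two alkene carbons of the four-membered ring come from a terminal alkyne.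

Key step: step 6

Remark on the chemistry: the target is read as CH3–CH(OH)–(CH2)15–aryl with an S carbinol. C16 alkyne plus C3 epoxide gives a C19 chain. Its C18 and C19 become cyclobutenone C3 and C2, and later arene C5 and C4, which leaves the required 17-carbon chain. No step breaks the C–O bond of the stereocentre, so the optical purity is that of the purchased epoxide.

Step 1
Reactants: 1 1-hexadecyne; 2 (S)-propylene oxide
Product: 4 (S)-nonadec-4-yn-2-ol, via lithium hexadec-1-ynide 3 (not isolated)
Conditions: n-BuLi, THF, –78 °C; BF3·OEt2, then 2, –78 °C; H2O quench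
Reagents that add atoms: none
Why: BF3-assisted SN2 opening of a terminal epoxide by a lithium acetylide (Yamaguchi–Hirao conditions) occurs at the unsubstituted CH2, so the C–O bond of the stereocentre stays intact and the S configuration of 2 passes unchanged into 4.

Step 2
Reactants: 4 (S)-nonadec-4-yn-2-ol
Product: 6 (S)-nonadec-18-yn-2-ol, via dipotassium alkoxide acetylide 5 (not isolated)
Conditions: KH (4 equiv), H2N(CH2)3NH2 (KAPA), 0 °C → rt; H2O quench
Reagents that add atoms: none
Why: In the alkyne zipper isomerisation, reversible propargyl/allenyl proton shifts move the triple bond along the unbranched chain, the alkoxide-bearing C2 blocks the other direction and is not deprotonated, and irreversible formation of the terminal acetylide drains the equilibrium, a process known to leave secondary carbinol centres unchanged.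

Step 3
Reactants: 6 (S)-nonadec-18-yn-2-ol
Product: 7 (S)-nonadec-18-yn-2-yl benzoate
Conditions: BzCl, Et3N, DMAP (cat.), CH2Cl2, 0 °C → rt
Reagents that add atoms: benzoyl chloride, O=C(Cl)c1ccccc1
Why: Routine DMAP-catalysed O-acylation leaves the C–O bond of the stereocentre untouched, and an ester is preferred to a silyl ether because it keeps the carbinol oxygen a poor Lewis base in the later BBr3 step (silyl ethers and free secondary alcohols can be turned into bromides by that reagent) while tolerating zinc, acetic acid and heat.

Step 4
Reactants: 7 (S)-nonadec-18-yn-2-yl benzoate; 8 trichloroacetyl chloride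
Product: 10 (S)-17-(4,4-dichloro-3-oxocyclobut-1-en-1-yl)heptadecan-2-yl benzoate, via dichloroketene 9 (not isolated)
Conditions: 8 (2 equiv, slow addition), Zn–Cu couple, Et2O/DME, rt
Reagents that add atoms: none
Why: In this ketene–alkyne [2+2] cycloaddition, dichloroketene released by zinc dechlorination of 8 adds to the terminal alkyne with the CH terminus bonding to the ketene carbonyl carbon, which places the chain at ring C3, while DME ties up the zinc chloride.

Step 5
Reactants: 10 (S)-17-(4,4-dichloro-3-oxocyclobut-1-en-1-yl)heptadecan-2-yl benzoate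
Product: 11 (S)-17-(3-oxocyclobut-1-en-1-yl)heptadecan-2-yl benzoate
Conditions: Zn dust, AcOH, TMEDA, EtOH, 0 °C → rt
Reagents that add atoms: none
Why: Reductive dechlorination with TMEDA-buffered Zn/AcOH, the standard method for 4,4-dichlorocyclobutenones, removes both chlorines (also from any isomer formed by allylic chloride shift) without reducing the enone, moving the double bond or touching the ester.

Step 6
Reactants: 11 (S)-17-(3-oxocyclobut-1-en-1-yl)heptadecan-2-yl benzoate; 12 ethoxyacetylene
Product: 17 (S)-17-(3-ethoxy-5-hydroxyphenyl)heptadecan-2-yl benzoate, via vinylketene 13 (not isolated), via 4-alkenylcyclobutenone 14 (not isolated), via dienylketene 15 (not isolated), via cyclohexadienone 16 (not isolated)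
Conditions: 12 (3 equiv, ca. 40 wt% in hexanes), toluene, sealed tube, 80 °C; vent surplus 12, then 110–120 °C
Reagents that add atoms: none
Why: This is a Danheiser benzannulation, a neutral thermal pericyclic cascade in which the C1–C4 σ bond of the cyclobutenone breaks at about 80 °C in a 4π electrocyclic opening to give vinylketene 13, whose ketene C=C adds the alkyne in a [2+2] cycloaddition to give 14. A second 4π opening of 14 gives dienylketene 15, the benzene ring is closed by thermal disrotatory 6π electrocyclisation between the ketene carbon and the terminal CH2, and enolisation of 16 delivers the phenol. The only selectivity needed is the orientation of the alkyne, and polarity fixes it, because the electron-rich CH terminus of the ynol ether attacks the electrophilic ketene carbon, so OEt ends up meta to the new OH and both are meta to the chain. The closest known reaction type is the annulation of simple 3-alkylcyclobutenones with alkoxyalkynes to give 5-alkylresorcinol monoethers. No stereocentre is created in 17 (the sp3 ring carbon of 14 is transient), and the remote ester-bearing centre is inert to neutral heating. The alkyne is used in excess so that it outcompetes acylation of the product phenol by the vinylketene, and its surplus is vented before the temperature is raised because ethoxyacetylene undergoes retro-ene fragmentation above about 100 °C.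

Step 7
Reactants: 17 (S)-17-(3-ethoxy-5-hydroxyphenyl)heptadecan-2-yl benzoate
Product: 18 (S)-17-(3,5-dihydroxyphenyl)heptadecan-2-yl benzoate
Conditions: BBr3 (4 equiv), CH2Cl2, –78 → 0 °C; H2O quench
Reagents that add atoms: none
Why: In this Lewis-acid aryl ether cleavage, BBr3 binds the ether oxygen and bromide removes the primary ethyl group by SN2, whereas the secondary benzoate, of the same CH3CH(OCOAr)CH2 type that withstands this reagent in resorcylic acid lactones, is only complexed reversibly at its carbonyl at or below 0 °C, so the stereocentre is not engaged.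

Step 8
Reactants: 18 (S)-17-(3,5-dihydroxyphenyl)heptadecan-2-yl benzoate
Product: 19 hansfordiol A, (S)-5-(16-hydroxyheptadecyl)benzene-1,3-diol
Conditions: K2CO3 (4 equiv), MeOH, 45 °C, Ar; then 1 M HCl
Reagents that add atoms: none
Why: Base-mediated transesterification (methanolysis) breaks only the acyl–oxygen bond, so the carbinol is released with retention, any aryl ester carried along from step 6 is cleaved as well, and argon protects the resorcinolate from air.

Compound list
1 | 1-hexadecyne | C#CCCCCCCCCCCCCCC | starting material
2 | (S)-propylene oxide, (S)-2-methyloxirane | C[C@H]1CO1 | starting material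
3 | lithium hexadec-1-ynide | [Li]C#CCCCCCCCCCCCCCC | intermediate
4 | (S)-nonadec-4-yn-2-ol | C[C@H](O)CC#CCCCCCCCCCCCCCC | intermediate
5 | dipotassium salt (C2 alkoxide, C19 acetylide) of (S)-nonadec-18-yn-2-ol | C[C@H]([O-])CCCCCCCCCCCCCCCC#[C-].[K+].[K+] | intermediate
6 | (S)-nonadec-18-yn-2-ol | C[C@H](O)CCCCCCCCCCCCCCCC#C | intermediate
7 | (S)-nonadec-18-yn-2-yl benzoate | C[C@H](OC(=O)c1ccccc1)CCCCCCCCCCCCCCCC#C | intermediate
8 | trichloroacetyl chloride | ClC(Cl)(Cl)C(Cl)=O | starting material
9 | dichloroketene | ClC(Cl)=C=O | intermediate
10 | (S)-17-(4,4-dichloro-3-oxocyclobut-1-en-1-yl)heptadecan-2-yl benzoate | C[C@H](OC(=O)c1ccccc1)CCCCCCCCCCCCCCCC1=CC(=O)C1(Cl)Cl | intermediate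
11 | (S)-17-(3-oxocyclobut-1-en-1-yl)heptadecan-2-yl benzoate | C[C@H](OC(=O)c1ccccc1)CCCCCCCCCCCCCCCC1=CC(=O)C1 | intermediate
12 | ethoxyacetylene | C#COCC | starting material
13 | vinylketene, (S)-18-methylidene-20-oxoicos-19-en-2-yl benzoate | C[C@H](OC(=O)c1ccccc1)CCCCCCCCCCCCCCCC(=C)C=C=O | intermediate
14 | (2S)-18-(2-ethoxy-4-oxocyclobut-2-en-1-yl)nonadec-18-en-2-yl benzoate (both epimers at the transient ring sp3 carbon) | C[C@H](OC(=O)c1ccccc1)CCCCCCCCCCCCCCCC(=C)C1C(=O)C=C1OCC | intermediate
15 | dienylketene, (S)-20-ethoxy-18-methylidene-22-oxodocosa-19,21-dien-2-yl benzoate (alkenyl and ketenyl groups cis on C19=C20) | C[C@H](OC(=O)c1ccccc1)CCCCCCCCCCCCCCCC(=C)/C=C(/OCC)C=C=O | intermediate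
16 | (S)-17-(3-ethoxy-5-oxocyclohexa-1,3-dien-1-yl)heptadecan-2-yl benzoate | C[C@H](OC(=O)c1ccccc1)CCCCCCCCCCCCCCCC1=CC(OCC)=CC(=O)C1 | intermediate
17 | (S)-17-(3-ethoxy-5-hydroxyphenyl)heptadecan-2-yl benzoate | C[C@H](OC(=O)c1ccccc1)CCCCCCCCCCCCCCCc1cc(O)cc(OCC)c1 | intermediate
18 | (S)-17-(3,5-dihydroxyphenyl)heptadecan-2-yl benzoate | C[C@H](OC(=O)c1ccccc1)CCCCCCCCCCCCCCCc1cc(O)cc(O)c1 | intermediate
19 | hansfordiol A, (S)-5-(16-hydroxyheptadecyl)benzene-1,3-diol | C[C@H](O)CCCCCCCCCCCCCCCc1cc(O)cc(O)c1 | target

Total step count: 8. Longest linear sequence: 8 steps (1 and 2 → 19).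

Steps most likely to fail

Risk 1, step 6. The vinylketene may be consumed by dimerisation or by acylating the phenol as it forms. The ynol ether may also be lost by retro-ene fragmentation before the second ring opening is complete. The fallback sets out from 2 and comes back at 19, and it brings the arene in ready-made instead of constructing it. 1-Tetradecyne (n-BuLi, BF3·OEt2, THF, –78 °C) opens 2 to give (S)-heptadec-4-yn-2-ol F1, and KAPA isomerisation gives (S)-heptadec-16-yn-2-ol F2. Sonogashira coupling (PdCl2(PPh3)2, CuI, Et3N, 70 °C) follows with 1,3-bis(benzyloxy)-5-bromobenzene F3, itself made from 5-bromoresorcinol with BnBr and K2CO3 in acetone. This gives (S)-17-[3,5-bis(benzyloxy)phenyl]heptadec-16-yn-2-ol F4. Hydrogenation over Pd/C (EtOAc/EtOH) saturates the alkyne and removes both benzyl groups in the same operation to give 19.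

Risk 2, step 7. The ethyl ether reacts more slowly than a methyl ether. Longer times or warming could bring on alkyl–oxygen fission at the Lewis-acid-complexed secondary ester, with substitution or erosion of configuration at the carbinol. The fallback sets out from 17 and comes back at 19, and it replaces the bromide-based cleavage by a hydride-based one. Methanolysis (K2CO3, MeOH) first gives (S)-3-ethoxy-5-(16-hydroxyheptadecyl)phenol F5. Treatment with excess Et3SiH and catalytic B(C6F5)3 (CH2Cl2, rt, Piers–Rubinsztajn-type dealkylative silylation) then silylates both hydroxyl groups and exchanges the ethyl group for SiEt3. This process stops at the silyl ether stage for aryl and secondary alkyl oxygens and gives the tris(triethylsilyl) ether F6. Dilute HCl in THF/MeOH then frees 19.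

Risk 3, step 4. Oligomerisation of dichloroketene may outrun cycloaddition to the unactivated alkyne, and the sensitive adduct may suffer chloride migration or decomposition during isolation. The fallback sets out from 7 and comes back at 11, bypassing 10 and step 5. It is a Ghosez keteniminium [2+2] cycloaddition run with N,N-dimethylacetamide, Tf2O and 2,4,6-collidine in 1,2-dichloroethane at reflux. The addition follows the same polarity-controlled orientation and gives the 3-alkylcyclobut-2-enylidene-dimethyliminium triflate F7, and hydrolysis with aqueous NaHCO3 gives 11.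

Further compounds
F1 | step 6 | (S)-heptadec-4-yn-2-ol | C[C@H](O)CC#CCCCCCCCCCCCC
F2 | step 6 | (S)-heptadec-16-yn-2-ol | C[C@H](O)CCCCCCCCCCCCCC#C
F3 | step 6 | 1,3-bis(benzyloxy)-5-bromobenzene | Brc1cc(OCc2ccccc2)cc(OCc2ccccc2)c1
F4 | step 6 | (S)-17-[3,5-bis(benzyloxy)phenyl]heptadec-16-yn-2-ol | C[C@H](O)CCCCCCCCCCCCCC#Cc1cc(OCc2ccccc2)cc(OCc2ccccc2)c1
F5 | step 7 | (S)-3-ethoxy-5-(16-hydroxyheptadecyl)phenol | C[C@H](O)CCCCCCCCCCCCCCCc1cc(O)cc(OCC)c1
F6 | step 7 | (S)-tris(triethylsilyl) ether of hansfordiol A | C[C@H](O[Si](CC)(CC)CC)CCCCCCCCCCCCCCCc1cc(O[Si](CC)(CC)CC)cc(O[Si](CC)(CC)CC)c1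
F7 | step 4 | (S)-N-[3-(16-benzoyloxyheptadecyl)cyclobut-2-en-1-ylidene]-N-methylmethanaminium triflate | C[C@H](OC(=O)c1ccccc1)CCCCCCCCCCCCCCCC1=CC(=[N+](C)C)C1.[O-]S(=O)(=O)C(F)(F)F
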